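- Answer these 4 questions about Friday's flask, in which a single-handed free catalyst meets a racemate and the reagent turns left-handed substrate into left-handed product; Sunday's run is the same recipe at twice the concentration.

| flask | left-handed substrate | right-handed substrate | reagent | free catalyst | remark | time |
|---|---|---|---|---|---|---|
| Friday's | 0.10 M | 0.10 M | 1.1 equiv | 0.1 mol% | the very flask that is asked about, followed so far |  |
| Sunday's | 0.20 M | 0.20 M | 1.1 equiv | 0.1 mol% | run made earlier |  |
| flask | 0.10 M | 0.10 M | 1.10 equiv | 0.1 mol% |  | 15 min |

| run | time / min | left-handed product / % |
|---|---|---|
| Friday's | 1.00 | 7.9 |
| Friday's | 1.33 | 8.7 |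
| Friday's | 2.00 | 9.6 |
| Friday's | 3.00 | 11.6 |
| Friday's | 5.00 | 12.0 |
| Friday's | 8.00 | 12.7 |
| Friday's | 12.0 | 12.8 |
| Sunday's | 2.00 | 12.6 |
| Sunday's | 4.00 | 13.8 |
| Sunday's | 6.00 | 13.0 |
| Sunday's | 8.00 | 13.7 |
| Sunday's | 10.0 | 13.4 |
| Sunday's | 12.0 | 13.3 |
| Sunday's | 15.0 | 13.5 |

(standard deviation of a reading: 0.3 percentage points)

- free catalyst is single-handed; left-handed substrate and right-handed substrate are mirror images of each other, charged as a racemate, each of them at the stated concentration
- left-handed product taken out counts as made
- additions bring no volume worth counting

- alpha: at 15 min add free catalyst, 50.0% of the amount charged, then wait 15 min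
- delta: at 15 min add reagent, 50.0% of the amount charged, then wait 15 min
- epsilon: change nothing and wait 15 min more
- beta: at 15 min take out 90% of the left-handed product then present, then wait 15 min

- left-handed product, in percent of the left-handed substrate and right-handed substrate together first charged, at 15 min
- the option that brings most further left-handed product ("none" if no option brings more than 2 percentage points) (alpha / delta / epsilon / beta / none)
- left-handed product present, with what was taken out counted in, in percent of the left-handed substrate and right-handed substrate together first charged, after alpha
- left-handed product present, with what was taken out counted in, in percent of the left-handed substrate and right-handed substrate together first charged, after delta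

- Take the symmetric case as the zero of the scale: let the reagent divide evenly between the hands, so that left-handed product receives half of the reagent charge, an even share of 27.5% of the substrates charged.
- Set the second amount against it, Friday's last reading of 12.8%, and define the return ρ, left-handed product read on the plateau over even share, 0.465.
- Check Sunday's run: its return, also a reading, is 0.491, so in these two runs ρ barely moves when substrates, reagent and catalyst double together.
- Note that Friday's last reading leaves 74.4% of the left-handed substrate unconverted.
- Commit, as my own wager that the readings cannot prove, to reagent as the limiting reagent, lost partly to something else. Then Friday's flask stays near 12.8%, and delta, earning at ρ, adds 6.4 percentage points, reaching 19.2%, while alpha adds nothing.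
- Hold the forecast against this: it gives 12.9%, best alpha, 18.3% after alpha and 12.9% after delta, reasoning that “Each catalyst therefore seems to deliver a fixed number of turnovers”. We part on catalyst against reagent.
- Read Friday's flask: 12.8%, best delta, 12.8% after alpha and 21.1% after delta.

    free catalyst + left-handed substrate ⇌ catalyst intermediate A (K = 18.0 /M, k = 10600 /M/s)
    free catalyst + right-handed substrate ⇌ catalyst intermediate B (K = 26.9 /M, k = 10300 /M/s)
    reagent + catalyst intermediate A → free catalyst + left-handed product (k = 137 /M/s)
    reagent + catalyst intermediate B → free catalyst + right-handed product (k = 65.0 /M/s)
    2 reagent → self-condensation product (k = 0.133 /M/s)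
    reagent → decomposition product (k = 3.55 × 10⁻⁵ /s)

- See what delta's gain rests on in Friday's flask: at 15.0 min the reagent stands at 0.0289% of its charge while 74.3% of the left-handed substrate remains free, and the run without the backward step from catalyst intermediate B to free catalyst and right-handed substrate gains 0.15 points from delta, not 8.2 points, so that step is a part of the reason. Apply ρ to delta's added reagent: it returns 0.598. Apply it to the neighbour flask charged with 0.280 equiv of reagent: that flask makes 5.65%, a return of 0.807.

The runs were computed for substances that don't exist; scatter was added.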